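**Plan**
- Retrosynthetic cuts, in order: C8–CH2 (prenyl), C4–C4a (aryl–acyl bond, closes ring C), O1–C2 (aryl ether), then the phenolic C–O bond of ring A.
- Enabling feature: C4a and C8 are the two carbons ortho to O1 and each has a methoxy-bearing neighbour (C5, C7). Before ring C exists, ring A therefore has a mirror plane through C8a and C6, and a 2,6-dibromo-3,5-dimethoxyphenyl ether has two equivalent C–Br bonds. One becomes C4–C4a; the other is then necessarily at C8, where the prenyl group goes.
- Forward: ring A is bought as 1,5-dibromo-2,4-dimethoxybenzene and hydroxylated between the bromines. A Mitsunobu coupling joins it to the C2–C3–C4 chain (a Weinreb amide). One flask then closes ring C by Br–Li exchange and acylation, and prenylates C8 by a second exchange while the C4 ketone stays masked as its lithium hemiaminal.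
- Stereochemistry: C2 comes from ethyl (R)-3-hydroxy-3-phenylpropanoate, inverted once in the Mitsunobu step to S. The free β-aryloxy ketone never meets base, so retro-oxa-Michael racemisation is avoided.

Key step: step 4

Remark: flavanone numbering (O1, C2, C3, C4, C4a, C5 to C8, C8a) is used; 1 and 5 are assumed to be purchasable, 5 as the single enantiomer.

**Step 1**
Reactants: 1 1,5-dibromo-2,4-dimethoxybenzene
Product: 4 2,6-dibromo-3,5-dimethoxyphenol, via aryllithium 2 (not isolated), via lithium aryltrimethoxyborate 3 (not isolated)
Conditions: LiN(iPr)2 (1.1 equiv), THF, −78 °C; B(OMe)3, −78 to 0 °C; AcOH, 30% aq H2O2, 0 °C to rt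
Reagents that add atoms: hydrogen peroxide, OO
Why: Deprotonative lithiation followed by borylation and peroxide oxidation: the proton between the two bromines is the most acidic ring proton, LiN(iPr)2 neither exchanges bromine nor removes the proton between the methoxy groups, and the C–B bond is oxidised to C–O at the same carbon.

**Step 2**
Reactants: 5 ethyl (R)-3-hydroxy-3-phenylpropanoate
Product: 6 (R)-3-hydroxy-N-methoxy-N-methyl-3-phenylpropanamide
Conditions: MeNH(OMe)·HCl (2 equiv), iPrMgCl (5 equiv), THF, −20 to 0 °C; aq NH4Cl
Reagents that add atoms: N,O-dimethylhydroxylamine hydrochloride, CNOC.Cl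
Why: Weinreb amide formation by aminolysis of the ester with the chloromagnesium amide made in the flask; the magnesium alkoxide of the β-hydroxy group should resist retro-aldol cleavage at this temperature and the stereocenter is not touched.

**Step 3**
Reactants: 4 2,6-dibromo-3,5-dimethoxyphenol; 6 (R)-3-hydroxy-N-methoxy-N-methyl-3-phenylpropanamide
Product: 7 (S)-3-(2,6-dibromo-3,5-dimethoxyphenoxy)-N-methoxy-N-methyl-3-phenylpropanamide
Conditions: PPh3, DIAD, THF (concentrated, ultrasound), 0 °C to rt
Reagents that add atoms: none
Why: Mitsunobu etherification: the acidic phenol 4 protonates the betaine and its phenoxide displaces the alkoxyphosphonium at the benzylic carbon in an SN2 step with inversion, turning the R carbinol of 6 into the S aryl ether carbon that becomes C2.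

**Step 4**
Reactants: 7 (S)-3-(2,6-dibromo-3,5-dimethoxyphenoxy)-N-methoxy-N-methyl-3-phenylpropanamide
Product: 12 candidone [(2S)-5,7-dimethoxy-8-(3-methylbut-2-en-1-yl)-2-phenylchroman-4-one], via aryllithium 8 (not isolated), via bromo lithium hemiaminal 9 (not isolated), via C8-lithiated hemiaminal 10 (not isolated), via prenylated lithium hemiaminal 11 (not isolated)
Conditions: t-BuLi (2.1 equiv), THF, −78 °C; t-BuLi (2.1 equiv), −78 °C; CuBr·SMe2 (0.2 equiv), prenyl bromide (3 equiv), −78 to −30 °C; AcOH, −78 °C to rt
Reagents that add atoms: 1-bromo-3-methylbut-2-ene (prenyl bromide), CC(C)=CCBr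
Why: Br–Li exchange at either of the two equivalent C–Br bonds of 7 gives aryllithium 8, whose carbanion (the future C4a) adds to the Weinreb amide carbonyl (the future C4) and closes ring C as the N,O-chelated lithium hemiaminal 9; a second Br–Li exchange at the remaining bromine, now necessarily at C8, gives 10, which is allylated under copper catalysis at the CH2 end of prenyl bromide to 11, and the acetic acid quench collapses the hemiaminal to the C4 ketone. The closest known reaction type is the Parham cyclisation of ortho-bromoaryl ethers onto Weinreb amides to give chroman-4-ones, combined with the known use of a Weinreb tetrahedral intermediate as a masked ketone during a further organolithium step. Ring C closes in a 6-exo-trig mode. No new stereocenter survives (the hemiaminal carbon becomes the carbonyl carbon), and C2 should keep the S configuration from step 3 because the β-aryloxy ketone is released only after all base is destroyed, which closes the retro-oxa-Michael path to the chalcone. The step needs exchange to outrun attack on, or α-deprotonation of, the amide by t-BuLi, which the fast exchange at a bromide flanked by two oxygen-bearing carbons at −78 °C should secure, and it needs substitution at C8 and not C6, which the mirror symmetry of ring A in 7 guarantees without any directing effect. Attack at the CH2 terminus of prenyl bromide is favoured because the other terminus would place a quaternary carbon between two ortho substituents.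

**Compound list**
1 | 1,5-dibromo-2,4-dimethoxybenzene | COc1cc(OC)c(Br)cc1Br | starting material
2 | 2,6-dibromo-3,5-dimethoxyphenyllithium | COc1cc(OC)c(Br)c([Li])c1Br | intermediate
3 | lithium (2,6-dibromo-3,5-dimethoxyphenyl)trimethoxyborate | COc1cc(OC)c(Br)c([B-](OC)(OC)OC)c1Br.[Li+] | intermediate
4 | 2,6-dibromo-3,5-dimethoxyphenol | COc1cc(OC)c(Br)c(O)c1Br | intermediate
5 | ethyl (R)-3-hydroxy-3-phenylpropanoate | O[C@@H](c1ccccc1)CC(=O)OCC | starting material
6 | (R)-3-hydroxy-N-methoxy-N-methyl-3-phenylpropanamide | O[C@@H](c1ccccc1)CC(=O)N(C)OC | intermediate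
7 | (S)-3-(2,6-dibromo-3,5-dimethoxyphenoxy)-N-methoxy-N-methyl-3-phenylpropanamide | COc1cc(OC)c(Br)c(O[C@H](c2ccccc2)CC(=O)N(C)OC)c1Br | intermediate
8 | (S)-3-(2-bromo-6-lithio-3,5-dimethoxyphenoxy)-N-methoxy-N-methyl-3-phenylpropanamide | COc1cc(OC)c([Li])c(O[C@H](c2ccccc2)CC(=O)N(C)OC)c1Br | intermediate
9 | lithium (2S)-8-bromo-5,7-dimethoxy-4-[methoxy(methyl)amino]-2-phenylchroman-4-olate (either configuration at C4) | COc1cc(OC)c2c(c1Br)O[C@H](c1ccccc1)CC2(O[Li])N(C)OC | intermediate
10 | lithium (2S)-8-lithio-5,7-dimethoxy-4-[methoxy(methyl)amino]-2-phenylchroman-4-olate | COc1cc(OC)c2c(c1[Li])O[C@H](c1ccccc1)CC2(O[Li])N(C)OC | intermediate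
11 | lithium (2S)-5,7-dimethoxy-4-[methoxy(methyl)amino]-8-(3-methylbut-2-en-1-yl)-2-phenylchroman-4-olate | COc1cc(OC)c2c(c1CC=C(C)C)O[C@H](c1ccccc1)CC2(O[Li])N(C)OC | intermediate
12 | candidone, (2S)-5,7-dimethoxy-8-(3-methylbut-2-en-1-yl)-2-phenylchroman-4-one | COc1cc(OC)c2c(c1CC=C(C)C)O[C@H](c1ccccc1)CC2=O | target

**Totals**
Total steps: 4. Longest linear sequence: 3 (steps 1, 3, 4 or steps 2, 3, 4).

**Steps most likely to fail**

Step 4. The lithium hemiaminal may collapse early during the second exchange or the allylation, which would lead to over-addition and base-induced opening of ring C, or the C8 aryllithium may be protonated before it is allylated. The fallback sets out from 7 and comes back at 12. Only the first exchange and ring closure are run (t-BuLi, 2.1 equiv, THF, −78 °C, then AcOH), which should give (2S)-8-bromo-5,7-dimethoxyflavanone F1. The prenyl group is then attached under neutral conditions by Stille coupling of F1 with tributyl(3-methylbut-2-en-1-yl)stannane, using Pd(P(t-Bu)3)2 (zerovalent palladium) in toluene at 60 to 80 °C, to give 12.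

Step 3. Displacement at the alkoxyphosphonium by the doubly ortho-substituted phenoxide may be slow, so that elimination to the cinnamamide or ionisation at the benzylic carbon (loss of optical purity) competes. The fallback sets out from 4 and 6 and comes back at 12. One bromine of 4 is removed (n-BuLi, 2.2 equiv, THF, −78 °C, then MeOH) to give the less hindered 2-bromo-3,5-dimethoxyphenol F2. Mitsunobu coupling of F2 with 6 (PPh3, DIAD, THF) should give (S)-3-(2-bromo-3,5-dimethoxyphenoxy)-N-methoxy-N-methyl-3-phenylpropanamide F3 with inversion. Parham cyclisation of F3 (t-BuLi, THF, −78 °C, then AcOH) should give (2S)-5,7-dimethoxyflavanone F4. Bromination with NBS (MeCN, 0 °C) is expected at C8, the less shielded ring A position, and gives the bromoflavanone F1, which is prenylated by the Stille coupling described for step 4 to give 12. This fallback gives up the symmetry control and depends on C8 versus C6 selectivity in the bromination.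

Step 1. Aryllithium 2 may lose lithium bromide (aryne formation), or borylation at the crowded carbon may be incomplete. The fallback sets out from 5, does without 4 and 7, and comes back at 12. Mitsunobu coupling of 5 with commercial 3,5-dimethoxyphenol (PPh3, DIAD, THF) should give ethyl (S)-3-(3,5-dimethoxyphenoxy)-3-phenylpropanoate F5. Mild saponification (LiOH, THF/H2O, 0 °C) gives (S)-3-(3,5-dimethoxyphenoxy)-3-phenylpropanoic acid F6. Intramolecular Friedel–Crafts acylation through the mixed anhydride (TFAA, CH2Cl2, 0 °C) closes the C4–C4a bond at either of the two equivalent ortho positions and gives (2S)-5,7-dimethoxyflavanone F4. F4 is then brominated at C8 to the bromoflavanone F1 and prenylated by Stille coupling to 12, as above.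

**Further compounds**
F1 | step 4 | (2S)-8-bromo-5,7-dimethoxy-2-phenylchroman-4-one | COc1cc(OC)c2c(c1Br)O[C@H](c1ccccc1)CC2=O
F2 | step 3 | 2-bromo-3,5-dimethoxyphenol | COc1cc(O)c(Br)c(OC)c1
F3 | step 3 | (S)-3-(2-bromo-3,5-dimethoxyphenoxy)-N-methoxy-N-methyl-3-phenylpropanamide | COc1cc(OC)c(Br)c(O[C@H](c2ccccc2)CC(=O)N(C)OC)c1
F4 | step 3 | (2S)-5,7-dimethoxy-2-phenylchroman-4-one | COc1cc(OC)c2c(c1)O[C@H](c1ccccc1)CC2=O
F5 | step 1 | ethyl (S)-3-(3,5-dimethoxyphenoxy)-3-phenylpropanoate | COc1cc(OC)cc(O[C@H](c2ccccc2)CC(=O)OCC)c1
F6 | step 1 | (S)-3-(3,5-dimethoxyphenoxy)-3-phenylpropanoic acid | COc1cc(OC)cc(O[C@H](c2ccccc2)CC(=O)O)c1
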